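It is easy to start the clock of Xa's loss at charging, but in alpha and beta Xa must first be born, and the clock of its loss starts then.

    Xo ⇌ Qi, rate k1*(cs1 - [Qi]) while solid is left; crystals form when [Qi] > cs1 (cs1 = 0.18 M, k1 = 0.38 /min)
    Xa ⇌ Ul (K2 = 0.89, k2 = 0.0017 /min)
    Xa → Ji (k3 = 0.0026 /min)
    Jy + Ry + Qi → Xa + 2 Qi (k4 = 3.2 /M²/min)
    Jy + Ry → Xa + Qi (k5 = 7.1 × 10⁻⁴ /M/min)

- alpha: Jy 0.20 M; Ry 0.240 M; time 3.0 h
- beta: Jy 0.20 M; Ry 0.240 M; time 10 h

1. which of the two there is more of at the end, alpha (Ji / Xa)
2. which of the two there is more of at the end, beta (Ji / Xa)
3. final Xa, as a percentage of the Jy charged, in alpha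
4. final Xa, as a percentage of the Jy charged, in beta

- for Qi the Xo is counted in
- as a solid, counted per litre of solution: Xo
- run time (alpha): 3.0 h

Alpha and beta are one recipe stopped at different times, so they share one birth curve and end at different ages. We replace that curve by its mean: we let the full charge of Jy, the limiting reagent with Ry charged above it, turn at the single moment when half of it has gone. We integrate the catalysed rate, seeded by the uncatalysed step, up to that point, where Qi is still below its solubility:

birth moment = 0.822 h

From then on Xa drains forward to Ul and to Ji:

drain = 0.00430 /min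

alpha: exp(−drain × age) = 57.0 %

beta: exp(−drain × age) = 9.37 %

This fraction of the charge, still Xa at the end when nothing comes back, is the survivor share. Setting the births as far as the birth moment to either side of the mean raises it by 2.25 % of itself, so the mean will do.

Of what drains, the fraction 60.5 % goes to Ji:

alpha: Ji = 26.0 %

beta: Ji = 54.8 %

So we expect more Xa than Ji in alpha and more Ji than Xa in beta.

The forecast, with “Xa forms on average at about an hour”, named Xa for alpha and Ji for beta, and gave 61 % and 18 % against our 57.0 % and 9.37 %.

The simulation gives 59.9 % Xa and 25.0 % Ji in alpha, and 17.9 % Xa and 60.8 % Ji in beta.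

In beta Xa ends low mainly through its turning into Ji: the run of beta without that step ends at 59.6 % Xa instead of 17.9 %. Our share for alpha stands close, but for beta it is about half of what the flask holds. The survivor share lets nothing return from Ul, and that return is a part of beta's Xa: the run of beta without the reverse step ends at 9.73 %, near our 9.37 %.

Take the neighbour of alpha with 0.34 M of Jy, where Ry is 0.706 equiv, so at most 70.6 % of the Jy can turn. With alpha's survivor share kept, we expect 40.2 % Xa; the simulation gives 38.9 %, with Ry at 0 % and 29 % of the Jy left.

The constants used here are those of an exercise, and the outcome is calculated.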